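**Plan**

- Retrosynthesis: the C7–C8 bond is cut first (C7 = benzylic carbinol carbon on the 3,4,5-trimethoxyphenyl ring; C8 = methyl-bearing carbon on the ether oxygen of the 2-methoxy-4-(methoxycarbonyl)phenyl ring), then the C8–O aryl ether bond.
- Forward: methyl vanillate is O-alkylated with racemic tert-butyl 2-bromopropanoate, the tert-butyl ester is cleaved, and the racemic α-aryloxy acid is joined to 3,4,5-trimethoxybenzaldehyde with loss of CO2. No ring is formed; the chain is joined last.
- Enabling feature: C8 carries the aryl ether oxygen, so a radical at C8 is oxygen-stabilised, forms readily by decarboxylation and is trapped by Cr(II). C7 is the carbonyl carbon of a non-enolisable aryl aldehyde. The carboxyl group on C8 is a temporary activating group that leaves as CO2 in the key step.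
- Stereochemistry: both centres (7S,8S, threo) are set in the key step by a chiral chromium catalyst. The step is stereoconvergent at C8, so the acid is used as the racemate.

Key step: step 3

Assumption: the sense of induction of the chromium–bis(oxazoline) catalyst cannot be predicted with confidence for this radical class; the ligand is meant to be the antipode that gives the (7S,8S) product, and the mirror-image ligand is the one to use if the first run should give the (7R,8R) series.

**Route**

Step 1
Reactants: 1 methyl 4-hydroxy-3-methoxybenzoate (methyl vanillate); 2 tert-butyl 2-bromopropanoate (racemic)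
Product: 3 tert-butyl 2-[2-methoxy-4-(methoxycarbonyl)phenoxy]propanoate (racemic)
Conditions: K2CO3, DMF, 60 °C
Reagents that add atoms: none
Why: Williamson ether synthesis, in which the phenoxide of 1 displaces bromide from the activated secondary α-bromo ester by SN2 while the hindered tert-butyl ester is not attacked; the racemic C8 centre is acceptable because it is erased in step 3.

Step 2
Reactants: 3 tert-butyl 2-[2-methoxy-4-(methoxycarbonyl)phenoxy]propanoate (racemic)
Product: 4 2-[2-methoxy-4-(methoxycarbonyl)phenoxy]propanoic acid (racemic)
Conditions: TFA, CH2Cl2, rt
Reagents that add atoms: none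
Why: Acidolysis of the tert-butyl ester (E1 loss of isobutene) should free the carboxylic acid while the methyl benzoate and both aryl ethers are stable to TFA.

Step 3
Reactants: 4 2-[2-methoxy-4-(methoxycarbonyl)phenoxy]propanoic acid (racemic, 1.5 equiv); 5 3,4,5-trimethoxybenzaldehyde
Product: 8 methyl 4-{[(1S,2S)-1-hydroxy-1-(3,4,5-trimethoxyphenyl)propan-2-yl]oxy}-3-methoxybenzoate, via 1-aryloxyethyl radical 6 (not isolated), via alkylchromium(III) complex 7 (not isolated)
Conditions: CrCl2 (10 mol %), chiral indane-fused bis(oxazoline) ligand (12 mol %), [Ir(dF(CF3)ppy)2(dtbbpy)]PF6 (2 mol %), 2,4,6-collidine (0.5 equiv), degassed THF–MeCN, 450 nm LEDs, 15 °C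
Reagents that add atoms: none
Why: Proposed new method: the excited Ir(III) photocatalyst oxidises the carboxylate of 4, loss of CO2 gives the planar oxygen-stabilised radical 6, ligated Cr(II) traps it as alkylchromium(III) 7, and 7 adds to the Cr-bound aldehyde 5 through a four-centre transition state, after which protonation of the Cr(III) alkoxide by 4 and reduction of Cr(III) by Ir(II) close both cycles. The closest known reaction types are the photoredox/chromium radical–polar crossover (Nozaki–Hiyama–Kishi-type) addition of α-heteroatom and allyl radicals to aldehydes and the chromium-mediated decarboxylative alkylation of aldehydes with redox-active esters; the asymmetric use of a free α-aryloxy acid is the untested part. No ring is closed. C8 is controlled by the chiral bis(oxazoline) on chromium: the configuration of racemic 4 is erased in 6 and the Cr–C bond of 7 forms reversibly, so both enantiomers of 4 should be funnelled into the diastereomer of 7 that reacts, with retention, to give 8S. C7 is controlled by the same ligand sphere, which fixes the exposed face of the cis-coordinated aldehyde; the threo relation is expected from a four-centre arrangement in which the C8–H sits between the trimethoxyphenyl ring and chromium, the aryloxy oxygen (supported by its ortho-methoxy group) stays on the chromium side next to the aldehyde hydrogen, and the methyl group points away from chromium. The step needs chemoselectivity for the aldehyde over the two methyl esters, which the low basicity and carbonyl selectivity of alkyl–Cr(III) should secure, and site selectivity for C8, which the carboxyl group of 4 fixes.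

**Compound list**

1 | methyl 4-hydroxy-3-methoxybenzoate (methyl vanillate) | COC(=O)c1ccc(O)c(OC)c1 | starting material
2 | tert-butyl 2-bromopropanoate (racemic) | CC(Br)C(=O)OC(C)(C)C | starting material
3 | tert-butyl 2-[2-methoxy-4-(methoxycarbonyl)phenoxy]propanoate (racemic) | COC(=O)c1ccc(OC(C)C(=O)OC(C)(C)C)c(OC)c1 | intermediate
4 | 2-[2-methoxy-4-(methoxycarbonyl)phenoxy]propanoic acid (racemic) | COC(=O)c1ccc(OC(C)C(=O)O)c(OC)c1 | intermediate
5 | 3,4,5-trimethoxybenzaldehyde | COc1cc(C=O)cc(OC)c1OC | starting material
6 | 1-[2-methoxy-4-(methoxycarbonyl)phenoxy]ethyl radical (planar at C8) | COC(=O)c1ccc(O[CH]C)c(OC)c1 | intermediate (not isolated)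
7 | {1-[2-methoxy-4-(methoxycarbonyl)phenoxy]ethyl}chromium(III) dichloride, (R) at the chromium-bearing carbon (productive diastereomer; bis(oxazoline) and solvent ligands on Cr not drawn) | COC(=O)c1ccc(O[C@@H](C)[Cr](Cl)Cl)c(OC)c1 | intermediate (not isolated)
8 | methyl 4-{[(1S,2S)-1-hydroxy-1-(3,4,5-trimethoxyphenyl)propan-2-yl]oxy}-3-methoxybenzoate (threo, 7S,8S) | COC(=O)c1ccc(O[C@@H](C)[C@@H](O)c2cc(OC)c(OC)c(OC)c2)c(OC)c1 | target

**Summary**

Total step count: 3. Longest linear sequence: 3 steps (1 → 3 → 4 → 8).

**Steps most likely to fail**

Step 3 (proposed new method). Three processes may defeat it: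
- poor facial or threo/erythro selectivity in the addition of the secondary α-aryloxyalkylchromium;
- protonolysis of the Cr–C bond by the free acid, or radical dimerisation, before C–C bond formation;
- chromium-mediated pinacol coupling of the aldehyde.

The fallback uses known chemistry, sets out from 5 (with 1) and returns at 8. A thiamine-diphosphate-dependent benzaldehyde lyase joins 5 to acetaldehyde (ThDP, Mg2+, buffer/DMSO, 30 °C), forming the same C7–C8 bond and giving (R)-2-hydroxy-1-(3,4,5-trimethoxyphenyl)propan-1-one F1. Mitsunobu etherification of F1 with 1 (PPh3, DIAD, THF, 0 °C) inverts C8 and should give methyl 3-methoxy-4-{[(2S)-1-oxo-1-(3,4,5-trimethoxyphenyl)propan-2-yl]oxy}benzoate F2. Non-chelating Felkin–Anh reduction of F2 (L-Selectride, THF, −78 °C) should then give the threo alcohol 8.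

Step 1. E2 loss of HBr from the secondary α-bromo ester may compete, followed by conjugate addition of the phenoxide to the resulting acrylate (regioisomeric ether), and SN2 by the ortho-substituted phenoxide may be slow. The fallback sets out from 1 and returns at 4. Mitsunobu etherification of 1 with racemic benzyl lactate (PPh3, DIAD, THF) should give benzyl 2-[2-methoxy-4-(methoxycarbonyl)phenoxy]propanoate F3 (racemic). Hydrogenolysis (H2, Pd/C, EtOAc) converts F3 into 4, so step 2 is bypassed as well.

Step 2. The tert-butyl cation may alkylate the electron-rich aryl ether ring, or acidolysis may stop short. The fallback sets out from 1 and returns at 4 without any carboxyl protection. The phenoxide of 1 is alkylated with the sodium salt of 2-bromopropanoic acid (NaH, 2.2 equiv, DMF, 0 to 60 °C, acidic work-up) to give 4 directly. No compound outside the list is made (F0).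

**Further compounds**

F1 | step 3 | (R)-2-hydroxy-1-(3,4,5-trimethoxyphenyl)propan-1-one | C[C@@H](O)C(=O)c1cc(OC)c(OC)c(OC)c1
F2 | step 3 | methyl 3-methoxy-4-{[(2S)-1-oxo-1-(3,4,5-trimethoxyphenyl)propan-2-yl]oxy}benzoate | COC(=O)c1ccc(O[C@@H](C)C(=O)c2cc(OC)c(OC)c(OC)c2)c(OC)c1
F3 | step 1 | benzyl 2-[2-methoxy-4-(methoxycarbonyl)phenoxy]propanoate (racemic) | COC(=O)c1ccc(OC(C)C(=O)OCc2ccccc2)c(OC)c1
F0 | step 2 | none | none
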